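**Retrosynthetic overview**

1. Endgame: the side-chain oxirane comes last (Shi epoxidation of a prenyl-type alkene); the three angelates come from one esterification of a triol; the ring oxirane comes from hydroxyl-directed epoxidation of a carvone-type allylic alcohol, whose temporary C–Si bond is then cleaved by fluoride.
2. Carbocycle: a (5S)-2-methyl-3-silylcyclohex-2-enone; the ketone becomes the C2 carbinol (Luche reduction) and α'-hydroxylation supplies the C3 oxygen.
3. Key disconnection: in the 7-oxabicyclo[4.1.0]heptane core the bonds C1–C2 and C5–C6 are cut together. This excises C1(CH3)–C6 as a propyne unit and leaves C2, C3, C4, C5 as a cyclobutanone (C2 = carbonyl). Enabling feature: the methyl-bearing oxirane carbon C1 sits next to an oxygenated carbon (C2, a latent ketone) and the oxirane CH (C6) next to the only ring methylene (C5), so the six-membered ring is an alkyne-expanded, strained four-membered ketone.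
4. The 3-substituted cyclobutanone comes from 3,3-dimethoxycyclobutane-1-carboxylic acid: methyl ketone, Shapiro formylation, Keck allylation (side-chain carbinol), cross-metathesis (prenyl terminus).
5. Ring order: cyclobutane (purchased) → cyclohexenone (step 8) → ring oxirane (step 12) → side-chain oxirane (step 15).

Key step: step 8

Assumption: 3,3-dimethoxycyclobutane-1-carboxylic acid, trimethyl(prop-1-yn-1-yl)silane and angelic acid are taken as commercial; the sense of induction of the chiral nickel catalyst in step 8 cannot be predicted safely, so the ligand antipode that gives the (5S) enone is to be fixed in a screen of both.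

**Route**

Step 1
Reactants: 1 3,3-dimethoxycyclobutane-1-carboxylic acid
Product: 3 1-(3,3-dimethoxycyclobutyl)ethan-1-one, via dilithium gem-diolate 2 (not isolated)
Conditions: MeLi (2.2 equiv), Et2O, 0 °C to rt; inverse quench into H2O at 0 °C
Reagents that add atoms: methyllithium, [Li]C
Why: Ketone synthesis from a carboxylic acid and an organolithium: the second MeLi adds to the lithium carboxylate to give a gem-diolate that is stable until hydrolysis, so over-addition should not occur; the ketal is inert and no stereocenter is formed.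

Step 2
Reactants: 3 1-(3,3-dimethoxycyclobutyl)ethan-1-one
Product: 4 (E)-N'-[1-(3,3-dimethoxycyclobutyl)ethylidene]-2,4,6-tri(propan-2-yl)benzenesulfonohydrazide
Conditions: 2,4,6-(iPr)3C6H2SO2NHNH2 (1.0 equiv), THF, rt, no acid
Reagents that add atoms: 2,4,6-tri(propan-2-yl)benzenesulfonohydrazide, CC(C)c1cc(C(C)C)c(S(=O)(=O)NN)c(C(C)C)c1
Why: Hydrazone formation from an unhindered methyl ketone needs no acid, so the dimethyl ketal should survive; the bulky arene suppresses ortho-lithiation in the next step.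

Step 3
Reactants: 4 (E)-N'-[1-(3,3-dimethoxycyclobutyl)ethylidene]-2,4,6-tri(propan-2-yl)benzenesulfonohydrazide
Product: 6 2-(3,3-dimethoxycyclobutyl)prop-2-enal, via vinyllithium 5 (not isolated)
Conditions: n-BuLi (2.1 equiv), THF, −78 to 0 °C; then DMF, −78 °C to rt; H2O
Reagents that add atoms: N,N-dimethylformamide, CN(C)C=O; n-butyllithium, [Li]CCCC (supplies only the lithium of 5)
Why: Shapiro reaction: deprotonation at N–H and then at the syn methyl group (the less hindered α-carbon), followed by loss of sulfinate and N2, should give the 1-substituted vinyllithium, which DMF formylates to the 2-substituted acrolein; no stereocenter is formed.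

Step 4
Reactants: 6 2-(3,3-dimethoxycyclobutyl)prop-2-enal
Product: 7 (3S)-2-(3,3-dimethoxycyclobutyl)hexa-1,5-dien-3-ol
Conditions: (S)-BINOL (20 mol %), Ti(OiPr)4 (10 mol %), 4 Å MS, allylSnBu3 (1.5 equiv), CH2Cl2, −20 °C; aq. NaHCO3
Reagents that add atoms: allyltributylstannane, C=CC[Sn](CCCC)(CCCC)CCCC
Why: Keck asymmetric allylation: the BINOL–titanium Lewis acid should deliver the allyl group to the Si face of the enal carbonyl and so set the (3S) carbinol under catalyst control.

Step 5
Reactants: 7 (3S)-2-(3,3-dimethoxycyclobutyl)hexa-1,5-dien-3-ol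
Product: 8 (3S)-2-(3,3-dimethoxycyclobutyl)-6-methylhepta-1,5-dien-3-ol
Conditions: second-generation Grubbs catalyst (H2IMes)(PCy3)Cl2Ru=CHPh (5 mol %), 2-methyl-2-butene (large excess), CH2Cl2, 40 °C
Reagents that add atoms: 2-methyl-2-butene, CC=C(C)C
Why: Olefin cross-metathesis with excess 2-methyl-2-butene should convert only the monosubstituted alkene into the prenyl-type alkene, because the hindered 1,1-disubstituted alkene is inert; the stereocenter is untouched.

Step 6
Reactants: 8 (3S)-2-(3,3-dimethoxycyclobutyl)-6-methylhepta-1,5-dien-3-ol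
Product: 9 tert-butyl{[(3S)-2-(3,3-dimethoxycyclobutyl)-6-methylhepta-1,5-dien-3-yl]oxy}dimethylsilane
Conditions: TBSCl, imidazole, DMF, rt
Reagents that add atoms: tert-butyldimethylsilyl chloride, CC(C)(C)[Si](C)(C)Cl
Why: Standard silylation of a secondary alcohol; it masks the allylic hydroxyl before the nickel step, and the ether should survive until step 13.

Step 7
Reactants: 9 tert-butyl{[(3S)-2-(3,3-dimethoxycyclobutyl)-6-methylhepta-1,5-dien-3-yl]oxy}dimethylsilane
Product: 10 3-[(3S)-3-(tert-butyldimethylsilyloxy)-6-methylhepta-1,5-dien-2-yl]cyclobutan-1-one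
Conditions: PPTS (20 mol %), acetone/H2O 9:1, 50 °C
Reagents that add atoms: water, O
Why: Mild acid-catalysed ketal hydrolysis; the pyridinium acid should be too weak to cleave the secondary silyl ether or to protonate the alkenes.

Step 8
Reactants: 10 3-[(3S)-3-(tert-butyldimethylsilyloxy)-6-methylhepta-1,5-dien-2-yl]cyclobutan-1-one; 11 trimethyl(prop-1-yn-1-yl)silane
Product: 12 (5S)-5-[(3S)-3-(tert-butyldimethylsilyloxy)-6-methylhepta-1,5-dien-2-yl]-2-methyl-3-(trimethylsilyl)cyclohex-2-en-1-one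
Conditions: Ni(cod)2 (10 mol %), BINOL-derived N,N-bis(1-phenylethyl)phosphoramidite (20 mol %; all-like diastereomer, as the enantiomer that delivers the (5S) enone), 11 (2 equiv, slow addition), PhMe, 90 °C
Reagents that add atoms: none
Why: Proposed new method: zerovalent nickel should couple the strained ketone C=O and the alkyne by oxidative cyclization to a spiro oxanickelacyclopentene (new bond from the carbonyl carbon to the methyl-bearing alkyne carbon, silicon-bearing carbon on nickel); strain-driven β-carbon elimination then opens one C(O)–CH2 bond of the four-membered ring to a seven-membered nickelacycle, and C(sp3)–C(sp2) reductive elimination forms the second bond and releases the enone. The closest known reaction type is the nickel/phosphine-catalysed intermolecular insertion of internal alkynes into 3-substituted cyclobutanones (achiral ligands, racemic products), together with the enantioselective intramolecular alkene insertion into cyclobutanones under nickel/chiral phosphoramidite catalysis; new here is the enantiotopic bond selection in the intermolecular alkyne case. The six-membered ring is closed by reductive elimination from the seven-membered metallacycle, a formal [4+2] ring expansion by two carbons and not a polar exo or endo cyclization. The only new stereocenter, C5 of the enone, arises because the two C(O)–CH2 bonds of 10 are enantiotopic at the ring; the chiral ligand on nickel is expected to decide which is cleaved, the side-chain carbinol being too remote to matter. The step needs alkyne regioselectivity, secured by the trimethylsilyl group, which prefers the nickel-bound carbon in the oxidative cyclization so that methyl ends next to the carbonyl, and chemoselectivity, secured by the ring strain of the cyclobutanone (the unstrained alkenes and the silyl ether should not react).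

Step 9
Reactants: 12 (5S)-5-[(3S)-3-(tert-butyldimethylsilyloxy)-6-methylhepta-1,5-dien-2-yl]-2-methyl-3-(trimethylsilyl)cyclohex-2-en-1-one
Product: 14 (5S,6S)-5-[(3S)-3-(tert-butyldimethylsilyloxy)-6-methylhepta-1,5-dien-2-yl]-6-hydroxy-2-methyl-3-(trimethylsilyl)cyclohex-2-en-1-one, via lithium dienolate 13 (not isolated)
Conditions: LiN(iPr)2 (1.1 equiv), THF, −78 °C; then 2-(benzenesulfonyl)-3-phenyloxaziridine, −78 °C; H2O
Reagents that add atoms: 2-(benzenesulfonyl)-3-phenyloxaziridine, O=S(=O)(c1ccccc1)N1OC1c1ccccc1; lithium diisopropylamide, CC(C)N([Li])C(C)C (supplies only the lithium of 13)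
Why: Kinetic α'-deprotonation gives the cross-conjugated enolate, and enolate hydroxylation with the N-sulfonyloxaziridine should occur anti to the adjacent C5 side chain to give the trans (5S,6S) ketol, which is also the thermodynamically preferred diequatorial epimer; the oxaziridine should not touch the isolated alkenes.

Step 10
Reactants: 14 (5S,6S)-5-[(3S)-3-(tert-butyldimethylsilyloxy)-6-methylhepta-1,5-dien-2-yl]-6-hydroxy-2-methyl-3-(trimethylsilyl)cyclohex-2-en-1-one
Product: 15 (5S,6S)-6-(tert-butyldimethylsilyloxy)-5-[(3S)-3-(tert-butyldimethylsilyloxy)-6-methylhepta-1,5-dien-2-yl]-2-methyl-3-(trimethylsilyl)cyclohex-2-en-1-one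
Conditions: TBSCl, imidazole, DMF, rt
Reagents that add atoms: tert-butyldimethylsilyl chloride, CC(C)(C)[Si](C)(C)Cl
Why: Silylation of the secondary ketol hydroxyl under weakly basic conditions; the group later shields the upper face and prevents a competing homoallylic-hydroxyl-directed epoxidation in step 12.

Step 11
Reactants: 15 (5S,6S)-6-(tert-butyldimethylsilyloxy)-5-[(3S)-3-(tert-butyldimethylsilyloxy)-6-methylhepta-1,5-dien-2-yl]-2-methyl-3-(trimethylsilyl)cyclohex-2-en-1-one
Product: 16 (1S,5S,6S)-6-(tert-butyldimethylsilyloxy)-5-[(3S)-3-(tert-butyldimethylsilyloxy)-6-methylhepta-1,5-dien-2-yl]-2-methyl-3-(trimethylsilyl)cyclohex-2-en-1-ol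
Conditions: NaBH4, CeCl3·7H2O, MeOH, −78 to −40 °C
Reagents that add atoms: none
Why: Luche reduction: 1,2-selective axial hydride delivery to the half-chair enone with equatorial C5 and C6 substituents should give the equatorial (1S) alcohol, trans to the neighbouring silyloxy group and cis to the side chain (substrate control, as in the reduction of carvone to cis-carveol).

Step 12
Reactants: 16 (1S,5S,6S)-6-(tert-butyldimethylsilyloxy)-5-[(3S)-3-(tert-butyldimethylsilyloxy)-6-methylhepta-1,5-dien-2-yl]-2-methyl-3-(trimethylsilyl)cyclohex-2-en-1-ol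
Product: 17 (1R,2R,3S,4S,6R)-3-(tert-butyldimethylsilyloxy)-4-[(3S)-3-(tert-butyldimethylsilyloxy)-6-methylhepta-1,5-dien-2-yl]-1-methyl-6-(trimethylsilyl)-7-oxabicyclo[4.1.0]heptan-2-ol
Conditions: VO(acac)2 (5 mol %), t-BuOOH (1.5 equiv, decane), CH2Cl2, 0 °C to rt
Reagents that add atoms: tert-butyl hydroperoxide, CC(C)(C)OO
Why: Hydroxyl-directed epoxidation of an allylic alcohol: the vanadium alkoxide should deliver oxygen to the face of the tetrasubstituted vinylsilane syn to the hydroxyl, setting both oxirane carbons cis to it; the side-chain alkenes have no free hydroxyl nearby and should not react.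

Step 13
Reactants: 17 (1R,2R,3S,4S,6R)-3-(tert-butyldimethylsilyloxy)-4-[(3S)-3-(tert-butyldimethylsilyloxy)-6-methylhepta-1,5-dien-2-yl]-1-methyl-6-(trimethylsilyl)-7-oxabicyclo[4.1.0]heptan-2-ol
Product: 18 (1R,2R,3S,4S,6S)-4-[(3S)-3-hydroxy-6-methylhepta-1,5-dien-2-yl]-1-methyl-7-oxabicyclo[4.1.0]heptane-2,3-diol
Conditions: Bu4NF (4 equiv, wet), THF, rt to 50 °C
Reagents that add atoms: none
Why: Fluoride should cleave both O–Si bonds and also the C–Si bond on the oxirane through the configurationally stable oxiranyl anion (protodesilylation of α,β-epoxysilanes with retention), so C6 keeps its configuration with H in place of silicon; a cis-epoxy alcohol cannot undergo Payne rearrangement.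

Step 14
Reactants: 18 (1R,2R,3S,4S,6S)-4-[(3S)-3-hydroxy-6-methylhepta-1,5-dien-2-yl]-1-methyl-7-oxabicyclo[4.1.0]heptane-2,3-diol
Product: 19 (1S,2R,3S,4S,6S)-4-[(3S)-3-{[(2Z)-2-methylbut-2-enoyl]oxy}-6-methylhepta-1,5-dien-2-yl]-1-methyl-7-oxabicyclo[4.1.0]heptane-2,3-diyl bis[(2Z)-2-methylbut-2-enoate]
Conditions: angelic acid (4.5 equiv), 2,4,6-Cl3C6H2COCl, Et3N, PhMe, rt, filter off the ammonium chloride; then 18, PhMe, 80 °C
Reagents that add atoms: angelic acid [(2Z)-2-methylbut-2-enoic acid], C/C=C(/C)C(=O)O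
Why: Yamaguchi-type esterification through the mixed 2,4,6-trichlorobenzoic anhydride without a nucleophilic pyridine catalyst is the established way to acylate hindered alcohols with angelic acid without isomerization to the tiglate; no stereocenter is touched and the (Z) geometry comes from the acid.

Step 15
Reactants: 19 (1S,2R,3S,4S,6S)-4-[(3S)-3-{[(2Z)-2-methylbut-2-enoyl]oxy}-6-methylhepta-1,5-dien-2-yl]-1-methyl-7-oxabicyclo[4.1.0]heptane-2,3-diyl bis[(2Z)-2-methylbut-2-enoate]
Product: 20 CNP0258231.3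
Conditions: D-fructose-derived ketone 1,2:4,5-di-O-isopropylidene-β-D-erythro-2,3-hexodiulo-2,6-pyranose (30 mol %), Oxone (2KHSO5·KHSO4·K2SO4), K2CO3, Bu4NHSO4 (cat.), MeCN/dimethoxymethane/aq. borate buffer (pH about 10.5), 0 °C
Reagents that add atoms: potassium peroxymonosulfate, [K+].[O-]S(=O)(=O)OO
Why: Shi epoxidation: the chiral dioxirane should epoxidize only the electron-rich trisubstituted side-chain alkene (the angelates and the 1,1-disubstituted alkene next to an acyloxy group are electron-poor) through the spiro transition state that gives the (R)-oxirane under catalyst control.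

**Compound list**

1 | 3,3-dimethoxycyclobutane-1-carboxylic acid | OC(=O)C1CC(OC)(OC)C1 | starting material
2 | dilithium 1-(3,3-dimethoxycyclobutyl)ethane-1,1-diolate | [Li+].[Li+].CC([O-])([O-])C1CC(OC)(OC)C1 | intermediate
3 | 1-(3,3-dimethoxycyclobutyl)ethan-1-one | CC(=O)C1CC(OC)(OC)C1 | intermediate
4 | (E)-N'-[1-(3,3-dimethoxycyclobutyl)ethylidene]-2,4,6-tri(propan-2-yl)benzenesulfonohydrazide | C/C(C1CC(OC)(OC)C1)=N\NS(=O)(=O)c1c(C(C)C)cc(C(C)C)cc1C(C)C | intermediate
5 | [1-(3,3-dimethoxycyclobutyl)ethenyl]lithium | [Li]C(=C)C1CC(OC)(OC)C1 | intermediate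
6 | 2-(3,3-dimethoxycyclobutyl)prop-2-enal | C=C(C=O)C1CC(OC)(OC)C1 | intermediate
7 | (3S)-2-(3,3-dimethoxycyclobutyl)hexa-1,5-dien-3-ol | C=C([C@H](CC=C)O)C1CC(OC)(OC)C1 | intermediate
8 | (3S)-2-(3,3-dimethoxycyclobutyl)-6-methylhepta-1,5-dien-3-ol | C=C([C@H](CC=C(C)C)O)C1CC(OC)(OC)C1 | intermediate
9 | tert-butyl{[(3S)-2-(3,3-dimethoxycyclobutyl)-6-methylhepta-1,5-dien-3-yl]oxy}dimethylsilane | C=C([C@H](CC=C(C)C)O[Si](C)(C)C(C)(C)C)C1CC(OC)(OC)C1 | intermediate
10 | 3-[(3S)-3-(tert-butyldimethylsilyloxy)-6-methylhepta-1,5-dien-2-yl]cyclobutan-1-one | C=C([C@H](CC=C(C)C)O[Si](C)(C)C(C)(C)C)C1CC(=O)C1 | intermediate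
11 | trimethyl(prop-1-yn-1-yl)silane | CC#C[Si](C)(C)C | starting material
12 | (5S)-5-[(3S)-3-(tert-butyldimethylsilyloxy)-6-methylhepta-1,5-dien-2-yl]-2-methyl-3-(trimethylsilyl)cyclohex-2-en-1-one | C=C([C@H](CC=C(C)C)O[Si](C)(C)C(C)(C)C)[C@@H]1CC([Si](C)(C)C)=C(C)C(=O)C1 | intermediate
13 | lithium (5R)-5-[(3S)-3-(tert-butyldimethylsilyloxy)-6-methylhepta-1,5-dien-2-yl]-2-methyl-3-(trimethylsilyl)cyclohexa-1(6),2-dien-1-olate | C=C([C@H](CC=C(C)C)O[Si](C)(C)C(C)(C)C)[C@@H]1CC([Si](C)(C)C)=C(C)C(O[Li])=C1 | intermediate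
14 | (5S,6S)-5-[(3S)-3-(tert-butyldimethylsilyloxy)-6-methylhepta-1,5-dien-2-yl]-6-hydroxy-2-methyl-3-(trimethylsilyl)cyclohex-2-en-1-one | C=C([C@H](CC=C(C)C)O[Si](C)(C)C(C)(C)C)[C@@H]1CC([Si](C)(C)C)=C(C)C(=O)[C@H]1O | intermediate
15 | (5S,6S)-6-(tert-butyldimethylsilyloxy)-5-[(3S)-3-(tert-butyldimethylsilyloxy)-6-methylhepta-1,5-dien-2-yl]-2-methyl-3-(trimethylsilyl)cyclohex-2-en-1-one | C=C([C@H](CC=C(C)C)O[Si](C)(C)C(C)(C)C)[C@@H]1CC([Si](C)(C)C)=C(C)C(=O)[C@H]1O[Si](C)(C)C(C)(C)C | intermediate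
16 | (1S,5S,6S)-6-(tert-butyldimethylsilyloxy)-5-[(3S)-3-(tert-butyldimethylsilyloxy)-6-methylhepta-1,5-dien-2-yl]-2-methyl-3-(trimethylsilyl)cyclohex-2-en-1-ol | C=C([C@H](CC=C(C)C)O[Si](C)(C)C(C)(C)C)[C@@H]1CC([Si](C)(C)C)=C(C)[C@H](O)[C@H]1O[Si](C)(C)C(C)(C)C | intermediate
17 | (1R,2R,3S,4S,6R)-3-(tert-butyldimethylsilyloxy)-4-[(3S)-3-(tert-butyldimethylsilyloxy)-6-methylhepta-1,5-dien-2-yl]-1-methyl-6-(trimethylsilyl)-7-oxabicyclo[4.1.0]heptan-2-ol | C=C([C@H](CC=C(C)C)O[Si](C)(C)C(C)(C)C)[C@@H]1C[C@]2([Si](C)(C)C)O[C@]2(C)[C@H](O)[C@H]1O[Si](C)(C)C(C)(C)C | intermediate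
18 | (1R,2R,3S,4S,6S)-4-[(3S)-3-hydroxy-6-methylhepta-1,5-dien-2-yl]-1-methyl-7-oxabicyclo[4.1.0]heptane-2,3-diol | C=C([C@H](CC=C(C)C)O)[C@@H]1C[C@@H]2O[C@]2(C)[C@H](O)[C@H]1O | intermediate
19 | (1S,2R,3S,4S,6S)-4-[(3S)-3-{[(2Z)-2-methylbut-2-enoyl]oxy}-6-methylhepta-1,5-dien-2-yl]-1-methyl-7-oxabicyclo[4.1.0]heptane-2,3-diyl bis[(2Z)-2-methylbut-2-enoate] | C=C([C@H](CC=C(C)C)OC(=O)/C(C)=C\C)[C@@H]1C[C@@H]2O[C@]2(C)[C@H](OC(=O)/C(C)=C\C)[C@H]1OC(=O)/C(C)=C\C | intermediate
20 | CNP0258231.3, (1S,2R,3S,4S,6S)-4-{(3S)-4-[(2R)-3,3-dimethyloxiran-2-yl]-3-{[(2Z)-2-methylbut-2-enoyl]oxy}but-1-en-2-yl}-1-methyl-7-oxabicyclo[4.1.0]heptane-2,3-diyl bis[(2Z)-2-methylbut-2-enoate] | C=C([C@H](C[C@H]1OC1(C)C)OC(=O)/C(C)=C\C)[C@@H]1C[C@@H]2O[C@]2(C)[C@H](OC(=O)/C(C)=C\C)[C@H]1OC(=O)/C(C)=C\C | target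

**Step count and risks**

Total step count: 15. Longest linear sequence: 15 steps (1 to 20).

Steps most likely to fail:

1. Step 8 (proposed new method). The chiral nickel catalyst may discriminate poorly between the two enantiotopic C(O)–CH2 bonds, or the chiral ligand may slow the insertion so that alkyne oligomerization takes over. Fallback with known chemistry, setting out from 10 and coming back at 15: the ring stereocenter is set before the ring expansion by enantioselective deprotonation. Treatment of 10 with a chiral lithium amide (lithium bis[(S)-1-phenylethyl]amide or its antipode, TMSCl in situ, THF, −100 °C) should give the silyl enol ether tert-butyl{[(3S)-6-methyl-2-[(1R)-3-(trimethylsilyloxy)cyclobut-2-en-1-yl]hepta-1,5-dien-3-yl]oxy}dimethylsilane F1. Regeneration of the lithium enolate with MeLi and hydroxylation with 2-(benzenesulfonyl)-3-phenyloxaziridine, anti to the ring substituent, should give the trans ketol (2S,3S)-3-[(3S)-3-(tert-butyldimethylsilyloxy)-6-methylhepta-1,5-dien-2-yl]-2-hydroxycyclobutan-1-one F2. TBSCl/imidazole should give the silyl ether (2S,3S)-2-(tert-butyldimethylsilyloxy)-3-[(3S)-3-(tert-butyldimethylsilyloxy)-6-methylhepta-1,5-dien-2-yl]cyclobutan-1-one F3. The achiral system Ni(cod)2/PCy3 with 11 (PhMe, 90–100 °C) should then insert the alkyne into the less substituted C(O)–CH2 bond of F3, carry both stereocenters over and give 15 directly.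

2. Step 13. The carbon–silicon bond at the fully substituted oxirane carbon may resist fluoride, or the oxiranyl anion may open before it is protonated. Fallback, setting out from 15 and coming back at 18: silicon is removed at the enone stage by the masked-enone tactic. Copper hydride conjugate reduction of 15 ([(Ph3P)CuH]6 cat., PhMe2SiH, PhMe, rt) should give the silyl enol ether {[(5S,6S)-6-(tert-butyldimethylsilyloxy)-5-[(3S)-3-(tert-butyldimethylsilyloxy)-6-methylhepta-1,5-dien-2-yl]-2-methyl-3-(trimethylsilyl)cyclohex-1-en-1-yl]oxy}dimethyl(phenyl)silane F4. NBS (THF, −78 °C) should brominate it at the methyl-bearing carbon to give the bromo ketone (5S,6S)-2-bromo-6-(tert-butyldimethylsilyloxy)-5-[(3S)-3-(tert-butyldimethylsilyloxy)-6-methylhepta-1,5-dien-2-yl]-2-methyl-3-(trimethylsilyl)cyclohexan-1-one F5. On warming this should lose bromotrimethylsilane (desilylbromination) to give the silicon-free enone (5S,6S)-6-(tert-butyldimethylsilyloxy)-5-[(3S)-3-(tert-butyldimethylsilyloxy)-6-methylhepta-1,5-dien-2-yl]-2-methylcyclohex-2-en-1-one F6. Luche reduction (NaBH4, CeCl3·7H2O) should give the allylic alcohol (1S,5S,6S)-6-(tert-butyldimethylsilyloxy)-5-[(3S)-3-(tert-butyldimethylsilyloxy)-6-methylhepta-1,5-dien-2-yl]-2-methylcyclohex-2-en-1-ol F7. VO(acac)2/t-BuOOH should give the epoxy alcohol (1R,2R,3S,4S,6S)-3-(tert-butyldimethylsilyloxy)-4-[(3S)-3-(tert-butyldimethylsilyloxy)-6-methylhepta-1,5-dien-2-yl]-1-methyl-7-oxabicyclo[4.1.0]heptan-2-ol F8, and Bu4NF then has only the two O–Si bonds to cleave to reach 18.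

3. Step 14. Angelate may isomerize to tiglate during the slow acylation of the two hindered ring hydroxyls, acylation may stay incomplete, and chloride may open an oxirane at 80 °C. Fallback, setting out from 18 and coming back at 19: the (Z)-alkenes are built on the esters instead of being brought in. Esterification of 18 with 2-[bis(2,2,2-trifluoroethoxy)phosphoryl]propanoic acid (carbodiimide, DMAP, CH2Cl2, rt; no isomerizable alkene present) should give the tris-phosphonate (1S,2R,3S,4S,6S)-4-[(3S)-3-({2-[bis(2,2,2-trifluoroethoxy)phosphoryl]propanoyl}oxy)-6-methylhepta-1,5-dien-2-yl]-1-methyl-7-oxabicyclo[4.1.0]heptane-2,3-diyl bis{2-[bis(2,2,2-trifluoroethoxy)phosphoryl]propanoate} F9. Threefold Still–Gennari olefination (KN(SiMe3)2, 18-crown-6, THF, −78 °C; acetaldehyde) should give the three (Z)-2-methylbut-2-enoates of 19.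

Further compounds

F1 | step 8 | tert-butyl{[(3S)-6-methyl-2-[(1R)-3-(trimethylsilyloxy)cyclobut-2-en-1-yl]hepta-1,5-dien-3-yl]oxy}dimethylsilane | C=C([C@H](CC=C(C)C)O[Si](C)(C)C(C)(C)C)[C@@H]1CC(O[Si](C)(C)C)=C1
F2 | step 8 | (2S,3S)-3-[(3S)-3-(tert-butyldimethylsilyloxy)-6-methylhepta-1,5-dien-2-yl]-2-hydroxycyclobutan-1-one | C=C([C@H](CC=C(C)C)O[Si](C)(C)C(C)(C)C)[C@@H]1CC(=O)[C@H]1O
F3 | step 8 | (2S,3S)-2-(tert-butyldimethylsilyloxy)-3-[(3S)-3-(tert-butyldimethylsilyloxy)-6-methylhepta-1,5-dien-2-yl]cyclobutan-1-one | C=C([C@H](CC=C(C)C)O[Si](C)(C)C(C)(C)C)[C@@H]1CC(=O)[C@H]1O[Si](C)(C)C(C)(C)C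
F4 | step 13 | {[(5S,6S)-6-(tert-butyldimethylsilyloxy)-5-[(3S)-3-(tert-butyldimethylsilyloxy)-6-methylhepta-1,5-dien-2-yl]-2-methyl-3-(trimethylsilyl)cyclohex-1-en-1-yl]oxy}dimethyl(phenyl)silane (epimers at C3) | C=C([C@H](CC=C(C)C)O[Si](C)(C)C(C)(C)C)[C@@H]1CC([Si](C)(C)C)C(C)=C(O[Si](C)(C)c2ccccc2)[C@H]1O[Si](C)(C)C(C)(C)C
F5 | step 13 | (5S,6S)-2-bromo-6-(tert-butyldimethylsilyloxy)-5-[(3S)-3-(tert-butyldimethylsilyloxy)-6-methylhepta-1,5-dien-2-yl]-2-methyl-3-(trimethylsilyl)cyclohexan-1-one (epimers at C2 and C3) | C=C([C@H](CC=C(C)C)O[Si](C)(C)C(C)(C)C)[C@@H]1CC([Si](C)(C)C)C(C)(Br)C(=O)[C@H]1O[Si](C)(C)C(C)(C)C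
F6 | step 13 | (5S,6S)-6-(tert-butyldimethylsilyloxy)-5-[(3S)-3-(tert-butyldimethylsilyloxy)-6-methylhepta-1,5-dien-2-yl]-2-methylcyclohex-2-en-1-one | C=C([C@H](CC=C(C)C)O[Si](C)(C)C(C)(C)C)[C@@H]1CC=C(C)C(=O)[C@H]1O[Si](C)(C)C(C)(C)C
F7 | step 13 | (1S,5S,6S)-6-(tert-butyldimethylsilyloxy)-5-[(3S)-3-(tert-butyldimethylsilyloxy)-6-methylhepta-1,5-dien-2-yl]-2-methylcyclohex-2-en-1-ol | C=C([C@H](CC=C(C)C)O[Si](C)(C)C(C)(C)C)[C@@H]1CC=C(C)[C@H](O)[C@H]1O[Si](C)(C)C(C)(C)C
F8 | step 13 | (1R,2R,3S,4S,6S)-3-(tert-butyldimethylsilyloxy)-4-[(3S)-3-(tert-butyldimethylsilyloxy)-6-methylhepta-1,5-dien-2-yl]-1-methyl-7-oxabicyclo[4.1.0]heptan-2-ol | C=C([C@H](CC=C(C)C)O[Si](C)(C)C(C)(C)C)[C@@H]1C[C@@H]2O[C@]2(C)[C@H](O)[C@H]1O[Si](C)(C)C(C)(C)C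
F9 | step 14 | (1S,2R,3S,4S,6S)-4-[(3S)-3-({2-[bis(2,2,2-trifluoroethoxy)phosphoryl]propanoyl}oxy)-6-methylhepta-1,5-dien-2-yl]-1-methyl-7-oxabicyclo[4.1.0]heptane-2,3-diyl bis{2-[bis(2,2,2-trifluoroethoxy)phosphoryl]propanoate} (epimers at the phosphonate carbons) | C=C([C@H](CC=C(C)C)OC(=O)C(C)P(=O)(OCC(F)(F)F)OCC(F)(F)F)[C@@H]1C[C@@H]2O[C@]2(C)[C@H](OC(=O)C(C)P(=O)(OCC(F)(F)F)OCC(F)(F)F)[C@H]1OC(=O)C(C)P(=O)(OCC(F)(F)F)OCC(F)(F)F
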